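The target is a pyrrole ring carrying a methyl ester at C2 and, at C3, an unbranched nonadecyl chain that offers no functional handle. The plan therefore cuts the plain CH2–CH2 bond between chain carbons 2 and 3, counted from ring carbon C3, and makes it by a nickel-electrocatalytic doubly decarboxylative coupling of two redox-active esters. In one operation this joins a two-carbon arm on the ring to the seventeen-carbon residue of stearic acid, with both carboxyl carbons leaving as CO2. The precursor is an N-Boc pyrrole-2-carboxylate whose C3 carries a CH2CH2C(=O)O–N-phthalimide arm, reached by Heck coupling, hydrogenation and esterification; acid then removes the Boc group.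

Key step: step 6

Assumption: the electrolysis is run at constant current in an undivided cell with a sacrificial zinc anode and a reticulated vitreous carbon (RVC) cathode and is worked up with dilute aqueous HCl, so zinc ends as its chloride and phthalimide is recovered neutral. The target is achiral; the chain count is two carbons from the ring arm plus seventeen from stearic acid, giving nineteen.

Step 1
Reactants: 1 methyl 3-bromo-1H-pyrrole-2-carboxylate
Product: 2 1-tert-butyl 2-methyl 3-bromo-1H-pyrrole-1,2-dicarboxylate
Conditions: Boc2O (1.2 equiv), DMAP (0.1 equiv), MeCN, rt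
Reagents that add atoms: di-tert-butyl dicarbonate, CC(C)(C)OC(=O)OC(=O)OC(C)(C)C
Why: The pyrrole N–H, acidified by the C2 ester, is acylated by Boc2O under nucleophilic catalysis by DMAP (standard N-Boc protection), which removes the acidic proton and makes the C3–Br bond more electron-poor for the coming oxidative addition.

Step 2
Reactants: 2 1-tert-butyl 2-methyl 3-bromo-1H-pyrrole-1,2-dicarboxylate; 3 benzyl acrylate (1.5 equiv)
Product: 4 1-tert-butyl 2-methyl 3-[(E)-3-(benzyloxy)-3-oxoprop-1-en-1-yl]-1H-pyrrole-1,2-dicarboxylate
Conditions: Pd2(dba)3 (2 mol%), [(t-Bu)3PH]BF4 (8 mol%), Cy2NMe (1.5 equiv), 1,4-dioxane, 60 °C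
Reagents that add atoms: none
Why: Mizoroki–Heck reaction in which zerovalent palladium inserts into the C3–Br bond activated by the neighbouring ester and the N-Boc group, the pyrrolyl–palladium adds to the unsubstituted acrylate terminus and syn β-hydride elimination gives the E alkene, the mild temperature allowed by the bulky trialkylphosphine sparing the heat-sensitive N-Boc group.

Step 3
Reactants: 4 1-tert-butyl 2-methyl 3-[(E)-3-(benzyloxy)-3-oxoprop-1-en-1-yl]-1H-pyrrole-1,2-dicarboxylate
Product: 6 3-[1-(tert-butoxycarbonyl)-2-(methoxycarbonyl)-1H-pyrrol-3-yl]propanoic acid, via saturated benzyl ester 5 (not isolated)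
Conditions: H2 (1 atm), 10% Pd/C, EtOAc, rt
Reagents that add atoms: none
Why: Heterogeneous catalytic hydrogenation saturates the conjugated alkene and then hydrogenolyses the benzylic C–O bond in the same flask, while the N-acylated, ester-deactivated pyrrole ring, the Boc group and the methyl ester should be inert at one atmosphere and room temperature.

Step 4
Reactants: 6 3-[1-(tert-butoxycarbonyl)-2-(methoxycarbonyl)-1H-pyrrol-3-yl]propanoic acid; 7 N-hydroxyphthalimide (1.05 equiv)
Product: 8 1-tert-butyl 2-methyl 3-{3-[(1,3-dioxoisoindolin-2-yl)oxy]-3-oxopropyl}-1H-pyrrole-1,2-dicarboxylate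
Conditions: N,N'-diisopropylcarbodiimide (DIC, 1.1 equiv), DMAP (0.1 equiv), CH2Cl2, 0 °C to rt
Reagents that add atoms: none
Why: Steglich-type carbodiimide esterification in which the acid is activated by DIC and the O-nucleophilic N-hydroxyphthalimide is acylated under DMAP catalysis, giving the redox-active ester without touching the Boc carbamate or the methyl ester.

Step 5
Reactants: 9 stearic acid (octadecanoic acid); 7 N-hydroxyphthalimide (1.05 equiv)
Product: 10 1,3-dioxoisoindolin-2-yl octadecanoate
Conditions: DIC (1.1 equiv), DMAP (0.1 equiv), CH2Cl2, rt
Reagents that add atoms: none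
Why: The same Steglich-type carbodiimide esterification applied to an unfunctionalised fatty acid should give a crystalline redox-active ester that can be purified by recrystallisation.

Step 6
Reactants: 8 1-tert-butyl 2-methyl 3-{3-[(1,3-dioxoisoindolin-2-yl)oxy]-3-oxopropyl}-1H-pyrrole-1,2-dicarboxylate; 10 1,3-dioxoisoindolin-2-yl octadecanoate (3 equiv)
Product: 11 1-tert-butyl 2-methyl 3-nonadecyl-1H-pyrrole-1,2-dicarboxylate
Conditions: NiCl2·6H2O (20 mol%), 2,2':6',2''-terpyridine (20 mol%), DMF/THF, Zn(+)/RVC(−), undivided cell, constant current, rt; then dilute aq. HCl work-up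
Reagents that add atoms: none
Why: This is a nickel-electrocatalytic doubly decarboxylative cross-coupling of two alkyl redox-active esters, the reductive counterpart of a mixed Kolbe coupling: low-valent nickel–terpyridine, formed at the cathode from the divalent nickel precatalyst, passes one electron to each N-acyloxyphthalimide, whose radical anion breaks at the N–O bond and expels phthalimide anion and CO2 to leave a primary alkyl radical. The 2-(pyrrol-3-yl)ethyl and heptadecyl fragments are captured at nickel one after the other, and the dialkylnickel species reductively eliminates to forge the CH2–CH2 bond between chain carbons 2 and 3. No ring is closed and no stereocentre is created, so neither a mode of closure nor stereocontrol arises. The selectivity needed is cross-coupling over homodimerisation, which for two primary radicals of like reactivity is close to statistical and is therefore biased by three equivalents of the inexpensive ester 10, whose hydrocarbon dimer is non-polar and should elute from silica well ahead of 11. Chemoselectivity rests on the substrate design: the sacrificial zinc anode bears all oxidation so the electron-rich pyrrole is never oxidised, the N-Boc group removes the acidic N–H that could quench alkylnickel intermediates, and both fragments are unbranched primary radicals with no β-leaving group.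

Step 7
Reactants: 11 1-tert-butyl 2-methyl 3-nonadecyl-1H-pyrrole-1,2-dicarboxylate
Product: 12 methyl 3-nonadecyl-1H-pyrrole-2-carboxylate
Conditions: TFA/CH2Cl2 (1:4), 0 °C to rt
Reagents that add atoms: none
Why: Acidolysis of the N-Boc carbamate (protonation, loss of the tert-butyl cation as 2-methylpropene, decarboxylation of the carbamic acid) frees the pyrrole N–H, while the methyl ester and the alkyl chain are inert and the ester-deactivated pyrrole should tolerate the acid.

Compound list
1 | methyl 3-bromo-1H-pyrrole-2-carboxylate | COC(=O)c1[nH]ccc1Br | starting material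
2 | 1-tert-butyl 2-methyl 3-bromo-1H-pyrrole-1,2-dicarboxylate | COC(=O)c1c(Br)ccn1C(=O)OC(C)(C)C | intermediate
3 | benzyl acrylate | C=CC(=O)OCc1ccccc1 | starting material
4 | 1-tert-butyl 2-methyl 3-[(E)-3-(benzyloxy)-3-oxoprop-1-en-1-yl]-1H-pyrrole-1,2-dicarboxylate | COC(=O)c1c(/C=C/C(=O)OCc2ccccc2)ccn1C(=O)OC(C)(C)C | intermediate
5 | 1-tert-butyl 2-methyl 3-[3-(benzyloxy)-3-oxopropyl]-1H-pyrrole-1,2-dicarboxylate (saturated benzyl ester, not isolated) | COC(=O)c1c(CCC(=O)OCc2ccccc2)ccn1C(=O)OC(C)(C)C | intermediate
6 | 3-[1-(tert-butoxycarbonyl)-2-(methoxycarbonyl)-1H-pyrrol-3-yl]propanoic acid | COC(=O)c1c(CCC(=O)O)ccn1C(=O)OC(C)(C)C | intermediate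
7 | N-hydroxyphthalimide | ON1C(=O)c2ccccc2C1=O | starting material
8 | 1-tert-butyl 2-methyl 3-{3-[(1,3-dioxoisoindolin-2-yl)oxy]-3-oxopropyl}-1H-pyrrole-1,2-dicarboxylate | COC(=O)c1c(CCC(=O)ON2C(=O)c3ccccc3C2=O)ccn1C(=O)OC(C)(C)C | intermediate
9 | stearic acid (octadecanoic acid) | CCCCCCCCCCCCCCCCCC(=O)O | starting material
10 | 1,3-dioxoisoindolin-2-yl octadecanoate | CCCCCCCCCCCCCCCCCC(=O)ON1C(=O)c2ccccc2C1=O | intermediate
11 | 1-tert-butyl 2-methyl 3-nonadecyl-1H-pyrrole-1,2-dicarboxylate | CCCCCCCCCCCCCCCCCCCc1ccn(C(=O)OC(C)(C)C)c1C(=O)OC | intermediate
12 | methyl 3-nonadecyl-1H-pyrrole-2-carboxylate | CCCCCCCCCCCCCCCCCCCc1cc[nH]c1C(=O)OC | target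

Total step count: 7.
Longest linear sequence: 6 steps (steps 1, 2, 3, 4, 6 and 7); step 5 is a one-step branch.

Steps most likely to fail

Step 6. The cross-coupling may be eroded by statistical homodimerisation of each partner and by premature reduction of the alkyl radicals to alkanes. β-Hydride elimination from the 2-(pyrrolyl)ethylnickel species to a vinylpyrrole is a further loss pathway, and poor solubility of the waxy stearate ester could starve the cathode. Any Boc loss during electrolysis is harmless, because it converges on 12 in step 7. The fallback gives up the sp3–sp3 coupling for an sp2–sp3 coupling at the ring. It sets out from bromide 2: hydroboration of 1-nonadecene with 9-borabicyclo[3.3.1]nonane in THF should give 9-nonadecyl-9-borabicyclo[3.3.1]nonane F1. A B-alkyl Suzuki–Miyaura coupling of F1 with 2 (PdCl2(dppf), aqueous K3PO4, THF/DMF, 50 °C) should then deliver the whole chain at C3 and come back to the route at 11.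

Step 2. Oxidative addition at the crowded C3–Br bond beside the ester may be slow, allowing protodebromination, and warming with an amine base may cost the N-Boc group. The fallback sets out from 2 and replaces the Heck reaction by a Negishi coupling. Zinc insertion into benzyl 3-bromopropanoate (Zn dust, LiCl, THF, 40 °C) should give [3-(benzyloxy)-3-oxopropyl]zinc bromide F2. Coupling of F2 with 2 (Pd(OAc)2, SPhos, THF, rt to 50 °C) should install the saturated arm directly and come back to the route at 5, which the conditions of step 3 then hydrogenolyse to 6.

Step 4. The carbodiimide-activated acid may rearrange to an unreactive N-acylurea, and the activated ester may hydrolyse during chromatography, leaving acid and N-hydroxyphthalimide that would disturb the electrolysis. The fallback sets out from 6 and activates the acid as its chloride under neutral conditions. Treatment with 1-chloro-N,N,2-trimethylprop-1-en-1-amine in CH2Cl2 at 0 °C should give 1-tert-butyl 2-methyl 3-(3-chloro-3-oxopropyl)-1H-pyrrole-1,2-dicarboxylate F3. Acylation of N-hydroxyphthalimide 7 with F3 and Et3N in the same flask should come back to the route at 8, which can then be purified by crystallisation.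

Further compounds
F1 | step 6 | 9-nonadecyl-9-borabicyclo[3.3.1]nonane | CCCCCCCCCCCCCCCCCCCB1C2CCCC1CCC2
F2 | step 2 | [3-(benzyloxy)-3-oxopropyl]zinc bromide | Br[Zn]CCC(=O)OCc1ccccc1
F3 | step 4 | 1-tert-butyl 2-methyl 3-(3-chloro-3-oxopropyl)-1H-pyrrole-1,2-dicarboxylate | COC(=O)c1c(CCC(=O)Cl)ccn1C(=O)OC(C)(C)C
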